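**Target:** (2S)-2-(3,4-dimethoxyphenyl)-6-hydroxy-5,7-dimethoxy-2,3-dihydro-4H-chromen-4-one (a 6-hydroxy-5,7,3',4'-tetramethoxyflavanone; C2 is S).

**Retrosynthetic overview**
1. The free 6-OH is unmasked last from the benzyl ether 13; rings A and B are bought (syringaldehyde, veratraldehyde), and only ring C is built.
2. Ring C is cut at C2–C3. The retron is the β-aryloxy ketone O1–C2–C3–C4=O: C2 carries ring oxygen O1 and the electron-rich ring B (acetal level, readily ionised), and C3/C4 are the enol of an aryl ketone.
3. The precursor is therefore the cyclic enol acetal 11 (a 4-methylidene-1,3-benzodioxine). Its C2–O3 bond is not in the target; O3 becomes the C4 carbonyl oxygen in a catalytic asymmetric Petasis–Ferrier rearrangement (formal 1,3 O-to-C shift).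
4. 11 comes from salicylic acid 7 and veratraldehyde 8 (dioxinone 10, then carbonyl methylenation); 7 comes from syringaldehyde by benzylation, Dakin-type oxidation, ortho-formylation and Pinnick oxidation.
5. Ring order: ring A and ring B given; temporary 1,3-dioxine ring (step 5); ring C from it (step 7).

Key step: step 7

**Remarks.** Syringaldehyde, benzyl bromide and 3,4-dimethoxybenzaldehyde are taken as commercial. The squaramide of step 7 is a hydrogen-bond donor with a 3,5-bis(trifluoromethyl)anilino arm and a tert-leucine 2-arylpyrrolidine amide arm. Its sense of induction on this substrate cannot be read from precedent; both antipodes are accessible (L- or D-tert-leucine), and the one that should give (2S) in a first test run is the one meant.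

**Step 1**
Reactants: 1 syringaldehyde (4-hydroxy-3,5-dimethoxybenzaldehyde); 2 benzyl bromide
Product: 3 4-(benzyloxy)-3,5-dimethoxybenzaldehyde
Conditions: K2CO3, DMF, 60 °C
Reagents that add atoms: benzyl bromide (2), BrCc1ccccc1
Why: Williamson ether synthesis; the phenoxide of 1 is the only nucleophile and benzyl bromide is a reactive SN2 electrophile.

**Step 2**
Reactants: 3 4-(benzyloxy)-3,5-dimethoxybenzaldehyde
Product: 5 4-(benzyloxy)-3,5-dimethoxyphenol, via aryl formate 4 (not isolated)
Conditions: mCPBA, CH2Cl2, 0 °C to rt; then MeOH, K2CO3 (cat.), rt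
Reagents that add atoms: mCPBA, OOC(=O)c1cccc(Cl)c1
Why: Baeyer–Villiger oxidation in its Dakin-type mode; in the Criegee adduct the trialkoxyaryl group migrates in preference to hydride, and the formate is methanolysed in the same flask.

**Step 3**
Reactants: 5 4-(benzyloxy)-3,5-dimethoxyphenol
Product: 6 3-(benzyloxy)-6-hydroxy-2,4-dimethoxybenzaldehyde
Conditions: MgCl2, Et3N, (CH2O)n, MeCN, reflux; dilute HCl work-up
Reagents that add atoms: paraformaldehyde (as formaldehyde), C=O
Why: Casnati–Skattebøl ortho-formylation; the magnesium phenoxide delivers formaldehyde to the ortho carbon and a second formaldehyde oxidises the benzylic alkoxide by hydride transfer, and the two ortho positions of 5 are equivalent with the para position blocked.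

**Step 4**
Reactants: 6 3-(benzyloxy)-6-hydroxy-2,4-dimethoxybenzaldehyde
Product: 7 3-(benzyloxy)-6-hydroxy-2,4-dimethoxybenzoic acid
Conditions: NaClO2, NaH2PO4, 2-methyl-2-butene, t-BuOH/H2O, 0 °C to rt
Reagents that add atoms: sodium chlorite, [Na+].[O-]Cl=O
Why: Pinnick oxidation; chlorous acid adds to the aldehyde and fragments to the acid while 2-methyl-2-butene traps HOCl, so the electron-rich ring should not be chlorinated.

**Step 5**
Reactants: 7 3-(benzyloxy)-6-hydroxy-2,4-dimethoxybenzoic acid; 8 3,4-dimethoxybenzaldehyde (veratraldehyde)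
Product: 10 rac-6-(benzyloxy)-2-(3,4-dimethoxyphenyl)-5,7-dimethoxy-4H-1,3-benzodioxin-4-one, via bis(trimethylsilyl) salicylate 9 (not isolated)
Conditions: (Me3Si)2NH, CH2Cl2, rt, then evaporation; 8, Me3SiOTf (10 mol %), CH2Cl2, −78 °C; pyridine quench
Reagents that add atoms: 3,4-dimethoxybenzaldehyde (8), COc1ccc(C=O)cc1OC
Why: Silyl-transfer acetalisation as used for 1,3-dioxan-4-ones from β-hydroxy acids; Me3SiOTf activates the aldehyde, the silyl ester and silyl ether oxygens add in turn and (Me3Si)2O is lost irreversibly at a temperature where decarboxylation and Friedel–Crafts attack on ring A should not compete, and the acetal centre is made racemic on purpose because step 7 erases it.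

**Step 6**
Reactants: 10 rac-6-(benzyloxy)-2-(3,4-dimethoxyphenyl)-5,7-dimethoxy-4H-1,3-benzodioxin-4-one
Product: 11 rac-6-(benzyloxy)-2-(3,4-dimethoxyphenyl)-5,7-dimethoxy-4-methylidene-4H-1,3-benzodioxine
Conditions: Cp2TiMe2, toluene/THF, 65 °C, dark; filtration through basic Al2O3
Reagents that add atoms: dimethyltitanocene Cp2TiMe2, [CH3-].[CH3-].[Ti+4].c1cc[cH-]c1.c1cc[cH-]c1
Why: Petasis methylenation; Cp2Ti=CH2 formed by loss of methane adds [2+2] to the lactone carbonyl and the oxatitanacyclobutane collapses to the enol ether under neutral conditions that the acylal carbon C2 tolerates, as established for 1,3-dioxan-4-ones.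

**Step 7**
Reactants: 11 rac-6-(benzyloxy)-2-(3,4-dimethoxyphenyl)-5,7-dimethoxy-4-methylidene-4H-1,3-benzodioxine
Product: 13 (2S)-6-(benzyloxy)-2-(3,4-dimethoxyphenyl)-5,7-dimethoxy-2,3-dihydro-4H-chromen-4-one, via oxocarbenium triflate 12 (not isolated)
Conditions: chiral tert-leucine arylpyrrolidine squaramide (10 mol %), Et3SiOTf (8 mol %), 2,6-di-tert-butylpyridine (5 mol %), t-BuOMe, −78 °C, 0.02 M; Et3N quench
Reagents that add atoms: none
Why: Proposed new method: the squaramide binds the triflate of Et3SiOTf and raises its silylating power, the enol-ether oxygen O3 of 11 is silylated and the C2–O3 bond ionises to 12, in which an aryloxy-oxocarbenium ion (O1=C2, stabilised by the 3,4-dimethoxyphenyl ring) and the triethylsilyl enol ether of the C4 ketone sit in one molecule; the enol CH2 then attacks C2 and the silyl group returns to triflate, so the step is an isomerisation that turns over both catalysts. The closest known reaction types are the Me2AlCl-promoted Petasis–Ferrier rearrangement of 4-methylene-1,3-dioxanes to tetrahydropyran-4-ones, the chiral phosphoric acid catalysed aza-Petasis–Ferrier rearrangement, and the squaramide/silyl triflate catalysed enantioselective Mukaiyama addition of enol silanes to oxocarbenium ions made from aryl acetals; their union on a benzo-fused enol acetal is what is new. Ring C is closed by a 6-(enolendo)-endo-trig Mukaiyama–Prins-type attack of C3 on C2, the same recombination as in the parent rearrangement. The only stereocentre, C2, is planar in 12, so both enantiomers of racemic 11 converge, and its configuration is set by the chiral squaramide-bound triflate that stays paired with the cation and shields one face of C2 during the intramolecular attack. The step needs C2–O3 rather than C2–O1 ionisation, C- rather than O-recombination and cyclisation rather than intermolecular Friedel–Crafts alkylation: C2–O1 ionisation can only return 11, the enol oxygen is blocked by silicon, C–C bond formation is irreversible because it releases the C4 carbonyl group, and the ortho tether at high dilution and −78 °C favours the six-membered closure.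

**Step 8**
Reactants: 13 (2S)-6-(benzyloxy)-2-(3,4-dimethoxyphenyl)-5,7-dimethoxy-2,3-dihydro-4H-chromen-4-one
Product: 14 (2S)-2-(3,4-dimethoxyphenyl)-6-hydroxy-5,7-dimethoxy-2,3-dihydro-4H-chromen-4-one
Conditions: H2 (1 atm), 10% Pd/C, EtOAc, rt
Reagents that add atoms: none
Why: Hydrogenolysis of the aryl benzyl ether under neutral conditions, which should leave the base-labile C2 stereocentre (retro-oxa-Michael opening) and the more slowly cleaved cyclic C2–O1 ether intact if the reaction is stopped at full conversion of 13.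

**Compound list**
1 | syringaldehyde (4-hydroxy-3,5-dimethoxybenzaldehyde) | O=Cc1cc(OC)c(O)c(OC)c1 | starting material
2 | benzyl bromide | BrCc1ccccc1 | starting material
3 | 4-(benzyloxy)-3,5-dimethoxybenzaldehyde | O=Cc1cc(OC)c(OCc2ccccc2)c(OC)c1 | intermediate
4 | 4-(benzyloxy)-3,5-dimethoxyphenyl formate (not isolated) | O=COc1cc(OC)c(OCc2ccccc2)c(OC)c1 | intermediate
5 | 4-(benzyloxy)-3,5-dimethoxyphenol | Oc1cc(OC)c(OCc2ccccc2)c(OC)c1 | intermediate
6 | 3-(benzyloxy)-6-hydroxy-2,4-dimethoxybenzaldehyde | O=Cc1c(O)cc(OC)c(OCc2ccccc2)c1OC | intermediate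
7 | 3-(benzyloxy)-6-hydroxy-2,4-dimethoxybenzoic acid | OC(=O)c1c(O)cc(OC)c(OCc2ccccc2)c1OC | intermediate
8 | 3,4-dimethoxybenzaldehyde (veratraldehyde) | COc1ccc(C=O)cc1OC | starting material
9 | trimethylsilyl 3-(benzyloxy)-2,4-dimethoxy-6-[(trimethylsilyl)oxy]benzoate (not isolated) | C[Si](C)(C)OC(=O)c1c(O[Si](C)(C)C)cc(OC)c(OCc2ccccc2)c1OC | intermediate
10 | rac-6-(benzyloxy)-2-(3,4-dimethoxyphenyl)-5,7-dimethoxy-4H-1,3-benzodioxin-4-one | O=C1OC(c2ccc(OC)c(OC)c2)Oc2cc(OC)c(OCc3ccccc3)c(OC)c21 | intermediate
11 | rac-6-(benzyloxy)-2-(3,4-dimethoxyphenyl)-5,7-dimethoxy-4-methylidene-4H-1,3-benzodioxine | C=C1OC(c2ccc(OC)c(OC)c2)Oc2cc(OC)c(OCc3ccccc3)c(OC)c21 | intermediate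
12 | ring-opened aryloxy-oxocarbenium triflate carrying the triethylsilyl enol ether (not isolated) | COc1ccc(C=[O+]c2cc(OC)c(OCc3ccccc3)c(OC)c2C(=C)O[Si](CC)(CC)CC)cc1OC.[O-]S(=O)(=O)C(F)(F)F | intermediate
13 | (2S)-6-(benzyloxy)-2-(3,4-dimethoxyphenyl)-5,7-dimethoxy-2,3-dihydro-4H-chromen-4-one | COc1ccc([C@@H]2CC(=O)c3c(cc(OC)c(OCc4ccccc4)c3OC)O2)cc1OC | intermediate
14 | (2S)-2-(3,4-dimethoxyphenyl)-6-hydroxy-5,7-dimethoxy-2,3-dihydro-4H-chromen-4-one | COc1ccc([C@@H]2CC(=O)c3c(cc(OC)c(O)c3OC)O2)cc1OC | target

**Total step count:** 8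
**Longest linear sequence:** 8 steps (1 to 14)

**Steps most likely to fail**

**Step 7 (proposed new method).** The ion pair may discriminate the two faces of C2 poorly. The oxocarbenium ion may also alkylate the electron-rich ring A of a second molecule instead of closing the ring. The fallback uses known chemistry, sets out from 5 and returns at 13; it forms the C2–aryl bond instead of C2–C3. Phenol 5 should be C-acetylated ortho to the hydroxyl (Ac2O, BF3·OEt2, 60 °C) to give 1-[3-(benzyloxy)-6-hydroxy-2,4-dimethoxyphenyl]ethan-1-one F1. Heating with DMF dimethyl acetal should give (2E)-1-[3-(benzyloxy)-6-hydroxy-2,4-dimethoxyphenyl]-3-(dimethylamino)prop-2-en-1-one F2. Acid (TsOH, CH2Cl2) should close F2 to 6-(benzyloxy)-5,7-dimethoxy-4H-chromen-4-one F3. Enantioselective conjugate addition of 3,4-dimethoxyphenylboronic acid to F3 should then give 13 (Pd(OCOCF3)2, divalent palladium, chiral tert-butyl pyridine-oxazoline ligand of the antipode that gives 2S, NH4PF6, H2O, ClCH2CH2Cl, 60 °C), and step 8 follows unchanged.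

**Step 5.** The electron-rich salicylic acid may lose CO2 under acid, the activated aldehyde may attack ring A, or the acylal may hydrolyse during isolation. The fallback sets out from 7 and 8 and returns at 10; it forms the first C–O bond by base-mediated alkylation instead of acid condensation. Veratraldehyde 8 should be converted (HC(OMe)3, TsOH cat., MeOH) to 4-(dimethoxymethyl)-1,2-dimethoxybenzene F4. Acetyl chloride should turn F4 in the flask into 4-[chloro(methoxy)methyl]-1,2-dimethoxybenzene F5. The caesium carboxylate of 7 (Cs2CO3, DMF, 0 °C) should be alkylated by F5 to (3,4-dimethoxyphenyl)(methoxy)methyl 3-(benzyloxy)-6-hydroxy-2,4-dimethoxybenzoate F6. The phenol of F6 should then close onto the acylal carbon with loss of methanol (PPTS cat., toluene, 5 Å sieves) to give 10.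

**Step 6.** Methylenation of the di-ortho-substituted lactone may be slow at the temperature the acylal survives, and titanium residues may trigger a premature, racemic rearrangement of 11. The fallback sets out from 5 and returns at 12, and so at 13; it reaches the same ion pair from an acyclic precursor without the temporary ring. The acetophenone F1 (made from 5 as above) should be O-alkylated with the chloro ether F5 (i-Pr2NEt, CH2Cl2, 0 °C) to give 1-{3-(benzyloxy)-6-[(3,4-dimethoxyphenyl)(methoxy)methoxy]-2,4-dimethoxyphenyl}ethan-1-one F7. Enolisation and silylation (KN(SiMe3)2, Et3SiCl, THF, −78 °C) should give {1-[3-(benzyloxy)-6-[(3,4-dimethoxyphenyl)(methoxy)methoxy]-2,4-dimethoxyphenyl]ethenyl}oxy(triethyl)silane F8. Under the catalyst system of step 7, the methoxy group of F8 should be ionised as Et3SiOMe to give 12, which closes to 13 as in the main route.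

**Further compounds**
F1 | step 7 | 1-[3-(benzyloxy)-6-hydroxy-2,4-dimethoxyphenyl]ethan-1-one | CC(=O)c1c(O)cc(OC)c(OCc2ccccc2)c1OC
F2 | step 7 | (2E)-1-[3-(benzyloxy)-6-hydroxy-2,4-dimethoxyphenyl]-3-(dimethylamino)prop-2-en-1-one | CN(C)/C=C/C(=O)c1c(O)cc(OC)c(OCc2ccccc2)c1OC
F3 | step 7 | 6-(benzyloxy)-5,7-dimethoxy-4H-chromen-4-one | O=c1ccoc2cc(OC)c(OCc3ccccc3)c(OC)c12
F4 | step 5 | 4-(dimethoxymethyl)-1,2-dimethoxybenzene | COC(OC)c1ccc(OC)c(OC)c1
F5 | step 5 | rac-4-[chloro(methoxy)methyl]-1,2-dimethoxybenzene | COC(Cl)c1ccc(OC)c(OC)c1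
F6 | step 5 | rac-(3,4-dimethoxyphenyl)(methoxy)methyl 3-(benzyloxy)-6-hydroxy-2,4-dimethoxybenzoate | COC(OC(=O)c1c(O)cc(OC)c(OCc2ccccc2)c1OC)c1ccc(OC)c(OC)c1
F7 | step 6 | rac-1-{3-(benzyloxy)-6-[(3,4-dimethoxyphenyl)(methoxy)methoxy]-2,4-dimethoxyphenyl}ethan-1-one | COC(Oc1cc(OC)c(OCc2ccccc2)c(OC)c1C(C)=O)c1ccc(OC)c(OC)c1
F8 | step 6 | rac-{1-[3-(benzyloxy)-6-[(3,4-dimethoxyphenyl)(methoxy)methoxy]-2,4-dimethoxyphenyl]ethenyl}oxy(triethyl)silane | COC(Oc1cc(OC)c(OCc2ccccc2)c(OC)c1C(=C)O[Si](CC)(CC)CC)c1ccc(OC)c(OC)c1
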